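## Retrosynthetic overview
1. Target ⇒ labda-8,13E-diene-6β,7α,15-triol, by peracetylation and then selective methanolysis of the primary allylic acetate.
2. Triol ⇒ 7α-hydroxy-8-en-6-one ester (one LiAlH4 reduction sets 6β-OH and frees C15-OH) ⇒ homoannular 6-silyloxy-6,8-diene (α-face osmylation sets C7) ⇒ 7-en-6-one ⇒ labda-7,13E-dienoate (allylic oxidation at C6).
3. Key disconnection: C4–C5 and C9–C10 together. Ring A and then ring B close in one enantioselective, proton-initiated cation–olefin cascade of acyclic all-E ethyl geranylgeranoate. The cascade halts at the labdane stage with the C13 enoate side chain intact.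
4. Ethyl geranylgeranoate ⇒ (5E,9E)-farnesylacetone + triethyl phosphonoacetate (Horner–Wadsworth–Emmons).

Assumption: farnesylacetone is bought as the single (5E,9E) grade, and the catalyst enantiomer that turns (3E,7E)-homofarnesol into (−)-ambrox protonates the same alkene face here and gives the 5S,10S series (written as S,S; otherwise its mirror image is used).

## Route

Step 1
Reactants: 1 (5E,9E)-farnesylacetone; 2 triethyl phosphonoacetate
Product: 3 ethyl (2E,6E,10E)-geranylgeranoate
Conditions: NaH, THF, 0 °C to rt; minor 2Z isomer removed on SiO2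
Reagents that add atoms: triethyl phosphonoacetate (2), CCOC(=O)CP(=O)(OCC)OCC
Why: Horner–Wadsworth–Emmons olefination of a methyl ketone gives mainly the E trisubstituted enoate (about 4:1), the isomers are separable, and no stereocentre is formed.

Step 2
Reactants: 3 ethyl (2E,6E,10E)-geranylgeranoate
Product: 4 ethyl labda-7,13E-dien-15-oate (5α-H, 9α-H, 10β-CH3; 5S,9S,10S)
Conditions: (S,S)-imidodiphosphorimidate Brønsted acid [two 3,3'-bis(spiro[cyclohexane-1,9'-fluoren]-2'-yl)-BINOL units, N,N'-bis(triflyl)] (5 mol %), (CF3)3COH, −10 °C, GC control; Et3N quench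
Reagents that add atoms: none
Why: Proposed new method: a Stork–Eschenmoser proton-initiated cation–olefin bicyclisation in which the confined chiral acid protonates the most accessible C14=C15 alkene of the chair–chair folded chain, so anti additions across the two E alkenes set 5α-H, 10β-CH3 and 9α-H in one event with the absolute sense fixed by the chiral anion; the hydrogen-bonded enoate is too electron-poor to attack the C8 cation, so the cascade stops after ring B as in the diterpene cyclase, and the bulky anion takes the exposed axial 7α-H rather than the buried 9α-H while any exocyclic isomer is re-protonated and recycled; the closest known reaction types are the imidodiphosphorimidate-catalysed asymmetric cyclisation of homofarnesol to ambrox in fluorinated alcohols and the SnCl4–binaphthol proton-initiated polyene cyclisations.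

Step 3
Reactants: 4 ethyl labda-7,13E-dien-15-oate
Product: 5 ethyl 6-oxolabda-7,13E-dien-15-oate (5α-H, 9α-H, 10β-CH3)
Conditions: CrO3, 3,5-dimethylpyrazole, CH2Cl2, −20 °C
Reagents that add atoms: chromium trioxide, O=[Cr](=O)=O
Why: Allylic oxidation (Salmond conditions) attacks C6, the only ring allylic CH2 of the electron-rich 7-ene, as known for drim-7-enes and labd-7-enes, while the 13-ene is deactivated by the ester and C5, C9 and C10 are untouched.

Step 4
Reactants: 5 ethyl 6-oxolabda-7,13E-dien-15-oate
Product: 6 ethyl 6-(trimethylsilyloxy)labda-6,8,13E-trien-15-oate (5α-H, 10β-CH3)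
Conditions: TMSCl, NaI, Et3N, MeCN, rt to 40 °C; pentane extraction, used crude
Reagents that add atoms: chlorotrimethylsilane, C[Si](C)(C)Cl
Why: Thermodynamic silyl dienol ether formation with TMSI made in situ, in which reversible 1,4-addition of TMSI and Zaitsev loss of HI towards C9 give the more substituted homoannular 6,8-diene; C9 is deliberately flattened, C5–H stays because a 5-ene would clash with the C4 methyls, and the ester is not enolised under soft conditions.

Step 5
Reactants: 6 ethyl 6-(trimethylsilyloxy)labda-6,8,13E-trien-15-oate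
Product: 8 ethyl 7α-hydroxy-6-oxolabda-8,13E-dien-15-oate, via silyl hemiketal diol 7 (not isolated)
Conditions: OsO4 (2 mol %), NMO·H2O (1.1 equiv), acetone–t-BuOH, −5 °C; used at once
Reagents that add atoms: N-methylmorpholine N-oxide, C[N+]1([O-])CCOCC1 (oxygen relayed by OsO4, O=[Os](=O)(=O)=O); water, O
Why: Rubottom-type α-hydroxylation by Upjohn catalytic osmylation, in which OsO4 takes the electron-rich, only trisubstituted C6=C7 enol ether bond (the C8=C9 bond is tetrasubstituted and next to quaternary C10, the enoate is electron-poor) from the α face opposite the axial C10 and 4β methyls, and collapse of the hemiketal leaves the 7α-OH.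

Step 6
Reactants: 8 ethyl 7α-hydroxy-6-oxolabda-8,13E-dien-15-oate
Product: 9 labda-8,13E-diene-6β,7α,15-triol
Conditions: LiAlH4, Et2O, −78 to 0 °C; H2O work-up
Reagents that add atoms: none
Why: Hydride reduction in which LiAlH4 reaches C6 only from the α face (the β face is closed by the two syn-axial methyls, and the 7α-alkoxyaluminate can deliver hydride internally) to give the axial 6β-OH, and in the same step reduces the enoate 1,2 to the E allylic alcohol; crystalline 9 is the point at which ee is upgraded by recrystallisation.

Step 7
Reactants: 9 labda-8,13E-diene-6β,7α,15-triol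
Product: 11 6β,7α-diacetoxylabda-8,13E-dien-15-ol (target; 5S,6S,7S,10S), via 6β,7α,15-triacetate 10 (not isolated)
Conditions: Ac2O, DMAP, pyridine, 40 °C; evaporate with toluene; K2CO3 (0.2 equiv), MeOH, 0 °C, TLC control
Reagents that add atoms: acetic anhydride, CC(=O)OC(C)=O
Why: DMAP-catalysed exhaustive acetylation followed by Zemplén-type transesterification, in which the unhindered primary allylic acetate is methanolysed far faster than the axial, doubly flanked 6β-acetate and the pseudoaxial 7α-acetate, and no stereocentre is touched.

## Compound list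
1 | (5E,9E)-farnesylacetone, (5E,9E)-6,10,14-trimethylpentadeca-5,9,13-trien-2-one | CC(C)=CCC/C(C)=C/CC/C(C)=C/CCC(C)=O | starting material
2 | triethyl phosphonoacetate | CCOC(=O)CP(=O)(OCC)OCC | starting material
3 | ethyl (2E,6E,10E)-geranylgeranoate | CC(C)=CCC/C(C)=C/CC/C(C)=C/CC/C(C)=C/C(=O)OCC | intermediate
4 | ethyl labda-7,13E-dien-15-oate (5α-H, 9α-H, 10β-CH3) | CCOC(=O)/C=C(\C)CC[C@H]1C(C)=CC[C@H]2C(C)(C)CCC[C@]12C | intermediate
5 | ethyl 6-oxolabda-7,13E-dien-15-oate | CCOC(=O)/C=C(\C)CC[C@H]1C(C)=CC(=O)[C@H]2C(C)(C)CCC[C@]12C | intermediate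
6 | ethyl 6-(trimethylsilyloxy)labda-6,8,13E-trien-15-oate | CCOC(=O)/C=C(\C)CCC1=C(C)C=C(O[Si](C)(C)C)[C@H]2C(C)(C)CCC[C@]12C | intermediate
7 | silyl hemiketal diol, ethyl 6α,7α-dihydroxy-6β-(trimethylsilyloxy)labda-8,13E-dien-15-oate | CCOC(=O)/C=C(\C)CCC1=C(C)[C@H](O)[C@@](O)(O[Si](C)(C)C)[C@H]2C(C)(C)CCC[C@]12C | intermediate
8 | ethyl 7α-hydroxy-6-oxolabda-8,13E-dien-15-oate | CCOC(=O)/C=C(\C)CCC1=C(C)[C@H](O)C(=O)[C@H]2C(C)(C)CCC[C@]12C | intermediate
9 | labda-8,13E-diene-6β,7α,15-triol | OC/C=C(\C)CCC1=C(C)[C@H](O)[C@@H](O)[C@H]2C(C)(C)CCC[C@]12C | intermediate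
10 | 6β,7α,15-triacetoxylabda-8,13E-diene | CC(=O)OC/C=C(\C)CCC1=C(C)[C@H](OC(C)=O)[C@@H](OC(C)=O)[C@H]2C(C)(C)CCC[C@]12C | intermediate
11 | 6β,7α-diacetoxylabda-8,13E-dien-15-ol (CNP0187815.1) | CC(=O)O[C@@H]1[C@@H](OC(C)=O)C(C)=C(CC/C(C)=C/CO)[C@@]2(C)CCCC(C)(C)[C@H]12 | target

## Step count and risks
Total steps: 7. Longest linear sequence: 7.

The steps most likely to fail are 2, 4 and 5.

**Step 2.** The risks are proton loss at the wrong site, drift to the tetrasubstituted alkene, leakage to a tricycle, or inhibition of the acid by the ester. The fallback sets out from 3 and returns at 4, and it separates ring formation from alkene placement.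
- Compound 3 is cyclised with a stoichiometric chiral Lewis-acid-assisted Brønsted acid: SnCl4 with (R)-2-(2-fluorobenzyloxy)-2'-hydroxy-1,1'-binaphthyl, plus one further equivalent of SnCl4 to occupy the ester, in toluene at −78 °C.
- At this temperature products are not re-protonated and the least hindered C17 proton is lost. This gives ethyl copalate, ethyl labda-8(17),13E-dien-15-oate F1.
- The exocyclic alkene is then moved into the ring by cobalt-hydride hydrogen-atom-transfer isomerisation with chloro{2,2'-[(1,1,2,2-tetramethylethane-1,2-diyl)bis(nitrilomethylidyne)]bis(4,6-di-tert-butylphenolato)}cobalt and PhSiH3 in benzene at rt.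
- The tertiary C8 radical gives back the accessible C7 hydrogen rather than the hindered C9 hydrogen, which yields 4.

**Step 4.** The risk is that amine-mediated γ-deprotonation takes a C17 methyl hydrogen and gives the exocyclic 6,8(17)-dienol ether. The fallback sets out from 5 and returns at 8.
- The base-mediated silylation is replaced by fully reversible acid-catalysed enol acetylation (isopropenyl acetate, TsOH, reflux).
- This equilibrates to the more substituted homoannular dienol acetate, ethyl 6-acetoxylabda-6,8,13E-trien-15-oate F2.
- α-Face osmylation of its C6=C7 bond (OsO4 catalytic, NMO) and collapse of the acetoxy hemiketal give 8. Any 7-O-acetyl migration product converges in the LiAlH4 step.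

**Step 5.** The risk is that α-ketol 8 tautomerises through the enediol to the conjugated 6-hydroxy-8-en-7-one, or that oxidation occurs at the γ position. The fallback sets out from 6 and returns at 9, and it avoids the ketone stage altogether.
- BH3·SMe2 in THF at 0 °C adds H to C6 and B to C7 of the enol ether bond, syn and from the α face. This places OSiMe3 at 6β and boron at 7α in one event.
- Oxidation with anhydrous Me3NO uses no protic medium, so the allylic borane is not protonolysed. Dilute citric acid then gives ethyl 6β,7α-dihydroxylabda-8,13E-dien-15-oate F3.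
- LiAlH4 reduces the ester to 9.

## Further compounds
F1 | step 2 | ethyl labda-8(17),13E-dien-15-oate (ethyl copalate; 5α-H, 9α-H, 10β-CH3) | CCOC(=O)/C=C(\C)CC[C@H]1C(=C)CC[C@H]2C(C)(C)CCC[C@]12C
F2 | step 4 | ethyl 6-acetoxylabda-6,8,13E-trien-15-oate | CCOC(=O)/C=C(\C)CCC1=C(C)C=C(OC(C)=O)[C@H]2C(C)(C)CCC[C@]12C
F3 | step 5 | ethyl 6β,7α-dihydroxylabda-8,13E-dien-15-oate | CCOC(=O)/C=C(\C)CCC1=C(C)[C@H](O)[C@@H](O)[C@H]2C(C)(C)CCC[C@]12C
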